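The chain is built ring by ring from ring A to ring H. Every diaryl ether bond is cut so that the ring being added is the electrophile (C1 = carbon bearing the oxygen from the previous ring). Rings B, D, F and H enter as para-formyl aryl fluorides (SNAr, then Dakin oxidation of CHO to the C4 oxygen). Rings C, E and G exploit that their oxygens map onto 2,3-dimethoxy-1,4-benzoquinone: the carbonyl oxygens become O on C6 (bridge to the next ring) and HO on C3, the equivalent CH carbons become C1 and C2–H. In the key step the C4 phenoxide of ring D displaces bromide from 5-bromo-2,3-dimethoxy-1,4-benzoquinone, installing the complete ring E in one operation; the precursor is tetramer phenol 18.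

Key step: step 12

Remark on the chemistry: rings are lettered A to H from the 2,4,6-trihydroxyphenoxy end. The target has no stereocentre and no stable stereoaxis. Compounds 1, 4 and 10 are assumed to be purchasable. All phenoxide, hydroquinone and polyphenol operations are run under argon with degassed solvents.

Step 1
Reactants: 1 4-fluoro-2,6-dimethoxybenzaldehyde
Product: 2 4-fluoro-2-hydroxy-6-methoxybenzaldehyde
Conditions: BCl3 (1.1 eq), CH2Cl2, −78 °C to 0 °C; then H2O
Reagents that add atoms: none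
Why: Chelation-directed Lewis acid demethylation, in which BCl3 bound to the formyl oxygen cleaves one ortho O–CH3 bond and the resulting six-membered aryloxyboron chelate ties up the reagent so that the second methoxy group survives.

Step 2
Reactants: 2 4-fluoro-2-hydroxy-6-methoxybenzaldehyde
Product: 3 2-benzyloxy-4-fluoro-6-methoxybenzaldehyde
Conditions: BnBr (1.1 eq), K2CO3, DMF, rt
Reagents that add atoms: benzyl bromide, BrCc1ccccc1
Why: Williamson ether synthesis on an acidic ortho-hydroxy aldehyde, run at room temperature so that the poorly nucleophilic phenoxide does not engage the aryl fluoride.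

Step 3
Reactants: 3 2-benzyloxy-4-fluoro-6-methoxybenzaldehyde; 4 2,4,6-trimethoxyphenol
Product: 5 2-benzyloxy-6-methoxy-4-(2,4,6-trimethoxyphenoxy)benzaldehyde (AB aldehyde)
Conditions: Cs2CO3 (1.5 eq), DMSO, 80 °C, Ar
Reagents that add atoms: none
Why: SNAr in which the cesium phenoxide of 4 displaces fluoride para to the formyl group, the two alkoxy groups sitting meta to the reacting carbon and therefore not destabilising the Meisenheimer intermediate.

Step 4
Reactants: 5 AB aldehyde
Product: 7 2-benzyloxy-6-methoxy-4-(2,4,6-trimethoxyphenoxy)phenol, via AB aryl formate 6 (not isolated)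
Conditions: mCPBA (1.1 eq), CH2Cl2, 0 °C to rt; aq. NaHCO3 wash; then K2CO3 (0.3 eq), MeOH, rt, Ar
Reagents that add atoms: mCPBA, OOC(=O)c1cccc(Cl)c1
Why: Dakin-type Baeyer–Villiger oxidation, in which the electron-rich 2,6-dioxygenated aryl group migrates in the Criegee adduct in preference to hydride and the aryl formate is then cleaved by mild methanolysis once the peracid has been removed.

Step 5
Reactants: 7 2-benzyloxy-6-methoxy-4-(2,4,6-trimethoxyphenoxy)phenol
Product: 8 1-benzyloxy-2,3-dimethoxy-5-(2,4,6-trimethoxyphenoxy)benzene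
Conditions: MeI (1.5 eq), K2CO3, DMF, rt
Reagents that add atoms: iodomethane, CI
Why: Williamson methylation of the phenoxide, which converts the former formyl position into the C4 methoxy group of ring B.

Step 6
Reactants: 8 1-benzyloxy-2,3-dimethoxy-5-(2,4,6-trimethoxyphenoxy)benzene
Product: 9 2,3-dimethoxy-5-(2,4,6-trimethoxyphenoxy)phenol (AB phenol)
Conditions: H2 (1 atm), Pd/C, EtOAc/MeOH, rt
Reagents that add atoms: none
Why: Catalytic hydrogenolysis cleaves only the benzylic C–O bond and leaves the methyl ethers and the diaryl ether intact, freeing the C5 oxygen of ring B.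

Step 7
Reactants: 10 2,3-dimethoxy-1,4-benzoquinone
Product: 12 5-bromo-2,3-dimethoxy-1,4-benzoquinone, via trans-dibromide 11 (not isolated)
Conditions: Br2 (1.0 eq), CH2Cl2, 0 °C; then NaOAc (1.5 eq), AcOH, rt
Reagents that add atoms: bromine, BrBr
Why: Bromination–dehydrobromination of a quinone, in which bromine adds anti across the unsubstituted C5=C6 bond and acetate then induces E1cB loss of HBr from the α-bromo ketone to restore the quinone.

Step 8
Reactants: 9 AB phenol; 12 5-bromo-2,3-dimethoxy-1,4-benzoquinone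
Product: 13 2,3-dimethoxy-5-[2,3-dimethoxy-5-(2,4,6-trimethoxyphenoxy)phenoxy]-1,4-benzoquinone (ABC quinone)
Conditions: 12 (1.1 eq), Cs2CO3 (1.1 eq), MeCN, −20 °C to 0 °C, Ar, dark; 9 added slowly
Reagents that add atoms: none
Why: Phenoxide addition–elimination on a bromoquinone, in which the loosely paired cesium phenoxide in a polar aprotic solvent at low temperature reacts through oxygen and the ring carbons of 9 are each flanked by two substituents, disfavouring C-attack.

Step 9
Reactants: 13 ABC quinone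
Product: 15 ABC mono-benzyl hydroquinone (ring C: C6–OH free; C3–OBn), via ABC hydroquinone 14 (not isolated)
Conditions: Na2S2O4 (3 eq), EtOAc/H2O, rt, Ar; organic phase dried and concentrated under Ar; then BnBr (1.0 eq), K2CO3 (1.5 eq), DMF, 0 °C to rt, Ar
Reagents that add atoms: benzyl bromide, BrCc1ccccc1
Why: Dithionite reduction of the quinone followed by sterically controlled Williamson benzylation, in which the OH flanked by OMe and the ring C–H is alkylated faster than the OH buried between OMe and the aryloxy group and limiting benzyl bromide prevents dialkylation.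

Step 10
Reactants: 15 ABC mono-benzyl hydroquinone; 1 4-fluoro-2,6-dimethoxybenzaldehyde
Product: 16 ABCD aldehyde
Conditions: 1 (1.3 eq), Cs2CO3 (2 eq), DMSO, 90 °C, Ar
Reagents that add atoms: none
Why: SNAr of the remaining, hindered phenoxide (O on C6 of ring C) on the fluoride para to the formyl group of 1, where the methoxy groups are meta to the site of attack.

Step 11
Reactants: 16 ABCD aldehyde
Product: 18 ABCD phenol, via ABCD aryl formate 17 (not isolated)
Conditions: mCPBA (1.1 eq), CH2Cl2, 0 °C to rt; aq. NaHCO3 wash; then K2CO3 (0.3 eq), MeOH, rt, Ar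
Reagents that add atoms: mCPBA, OOC(=O)c1cccc(Cl)c1
Why: Dakin-type Baeyer–Villiger oxidation with aryl migration of the 2,6-dimethoxyaryl group, the oxidation-prone phenol being liberated by methanolysis only after the peracid has been washed out.

Step 12
Reactants: 18 ABCD phenol; 12 5-bromo-2,3-dimethoxy-1,4-benzoquinone
Product: 19 ABCDE quinone
Conditions: 12 (1.1 eq), Cs2CO3 (1.1 eq), MeCN, −20 °C to 0 °C, Ar, dark; 18 added slowly
Reagents that add atoms: none
Why: The cesium phenoxide of 18 (oxygen on C4 of ring D) adds to C5 of 12 and the bromo-enolate expels bromide, or it adds to C6 and HBr is then lost by tautomerisation and β-elimination; because the 2,3-dimethoxyquinone core has a mirror plane through the midpoints of the C2–C3 and C5–C6 bonds, both paths give the same 5-aryloxyquinone 19. The closest known reaction type is the addition–elimination of phenoxides on halo-1,4-benzoquinones and halonaphthoquinones to give aryloxyquinones. No ring is closed and no stereocentre is formed; one C–O bond delivers ring E with all five oxygens in place at the quinone oxidation level. The step needs O- over C-attack, substitution at C5/C6 and not at the methoxy-bearing C2/C3, and a single addition. O-attack is secured because both ortho positions (methoxy on C3 and C5) and the para position (aryloxy on C1) of ring D are blocked; attack at C2/C3 is only a reversible vinylogous transesterification in which the aryloxide is the better leaving group, whereas loss of bromide is irreversible; and a slight excess of 12 at −20 °C without air keeps the free phenoxide concentration low, so the product is not attacked again and single-electron transfer is limited.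

Step 13
Reactants: 19 ABCDE quinone
Product: 21 ABCDE mono-benzyl hydroquinone (ring E: C6–OH free; C3–OBn), via ABCDE hydroquinone 20 (not isolated)
Conditions: Na2S2O4 (3 eq), EtOAc/H2O, rt, Ar; organic phase dried and concentrated under Ar; then BnBr (1.0 eq), K2CO3 (1.5 eq), DMF, 0 °C to rt, Ar
Reagents that add atoms: benzyl bromide, BrCc1ccccc1
Why: Dithionite reduction then sterically controlled Williamson benzylation of the hydroquinone OH next to the ring E C–H, the OH between OMe and the ring D aryloxy group staying free.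

Step 14
Reactants: 21 ABCDE mono-benzyl hydroquinone; 1 4-fluoro-2,6-dimethoxybenzaldehyde
Product: 22 ABCDEF aldehyde
Conditions: 1 (1.3 eq), Cs2CO3 (2 eq), DMSO, 90 °C, Ar
Reagents that add atoms: none
Why: SNAr of the hindered phenoxide on C6 of ring E at the fluoride para to the formyl group, no other ring in the chain carrying an activating group that could be displaced.

Step 15
Reactants: 22 ABCDEF aldehyde
Product: 24 ABCDEF phenol, via ABCDEF aryl formate 23 (not isolated)
Conditions: mCPBA (1.1 eq), CH2Cl2, 0 °C to rt; aq. NaHCO3 wash; then K2CO3 (0.3 eq), MeOH, rt, Ar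
Reagents that add atoms: mCPBA, OOC(=O)c1cccc(Cl)c1
Why: Dakin-type Baeyer–Villiger oxidation of the only carbonyl group in the molecule, followed by methanolysis of the aryl formate.

Step 16
Reactants: 24 ABCDEF phenol; 12 5-bromo-2,3-dimethoxy-1,4-benzoquinone
Product: 25 ABCDEFG quinone
Conditions: 12 (1.1 eq), Cs2CO3 (1.1 eq), MeCN, −20 °C to 0 °C, Ar, dark; 24 added slowly
Reagents that add atoms: none
Why: Phenoxide addition–elimination on the bromoquinone as in step 12, the 2,6-dimethoxy-4-aryloxyphenoxide of ring F having no free ortho or para carbon and the symmetric quinone giving one product from attack at either CH carbon.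

Step 17
Reactants: 25 ABCDEFG quinone
Product: 27 ABCDEFG mono-benzyl hydroquinone (ring G: C6–OH free; C3–OBn), via ABCDEFG hydroquinone 26 (not isolated)
Conditions: Na2S2O4 (3 eq), EtOAc/H2O, rt, Ar; organic phase dried and concentrated under Ar; then BnBr (1.0 eq), K2CO3 (1.5 eq), DMF, 0 °C to rt, Ar
Reagents that add atoms: benzyl bromide, BrCc1ccccc1
Why: Dithionite reduction then sterically controlled Williamson benzylation of the less hindered hydroquinone OH next to the ring G C–H.

Step 18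
Reactants: 27 ABCDEFG mono-benzyl hydroquinone; 1 4-fluoro-2,6-dimethoxybenzaldehyde
Product: 28 octamer aldehyde (17 OMe, 3 OBn, CHO on ring H)
Conditions: 1 (1.5 eq), Cs2CO3 (2 eq), DMSO, 90 °C, Ar
Reagents that add atoms: none
Why: SNAr of the hindered phenoxide on C6 of ring G at the fluoride para to the formyl group, completing the eight-ring chain.

Step 19
Reactants: 28 octamer aldehyde
Product: 30 octamer phenol, via octamer aryl formate 29 (not isolated)
Conditions: mCPBA (1.1 eq), CH2Cl2, 0 °C to rt; aq. NaHCO3 wash; then K2CO3 (0.3 eq), MeOH, rt, Ar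
Reagents that add atoms: mCPBA, OOC(=O)c1cccc(Cl)c1
Why: Dakin-type Baeyer–Villiger oxidation turns the last formyl group into the C4 oxygen of ring H.

Step 20
Reactants: 30 octamer phenol
Product: 31 CNP0175816.0
Conditions: BBr3 (60 eq), pentamethylbenzene (10 eq), CH2Cl2, −78 °C to rt, Ar; degassed H2O, 0 °C; EtOAc extraction and Sephadex LH-20 (degassed MeOH) under Ar
Reagents that add atoms: none
Why: Lewis acid ether cleavage, in which bromide removes each methyl group by SN2 from the boron-complexed ether, the benzyl groups ionise and are trapped by pentamethylbenzene in a Friedel–Crafts reaction that protects the electron-rich rings from C-benzylation, and the diaryl ether bonds, which offer no sp3 carbon, are left intact.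

Compound list
1 | 4-fluoro-2,6-dimethoxybenzaldehyde | O=Cc1c(OC)cc(F)cc1OC | starting material
2 | 4-fluoro-2-hydroxy-6-methoxybenzaldehyde | O=Cc1c(O)cc(F)cc1OC | intermediate
3 | 2-benzyloxy-4-fluoro-6-methoxybenzaldehyde | O=Cc1c(OC)cc(F)cc1OCc1ccccc1 | intermediate
4 | 2,4,6-trimethoxyphenol | COc1cc(OC)c(O)c(OC)c1 | starting material
5 | AB aldehyde: 2-benzyloxy-6-methoxy-4-(2,4,6-trimethoxyphenoxy)benzaldehyde | COc1cc(OC)c(Oc2cc(OC)c(C=O)c(OCc3ccccc3)c2)c(OC)c1 | intermediate
6 | AB aryl formate: 2-benzyloxy-6-methoxy-4-(2,4,6-trimethoxyphenoxy)phenyl formate | COc1cc(OC)c(Oc2cc(OC)c(OC=O)c(OCc3ccccc3)c2)c(OC)c1 | intermediate (not isolated)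
7 | 2-benzyloxy-6-methoxy-4-(2,4,6-trimethoxyphenoxy)phenol | COc1cc(OC)c(Oc2cc(OC)c(O)c(OCc3ccccc3)c2)c(OC)c1 | intermediate
8 | 1-benzyloxy-2,3-dimethoxy-5-(2,4,6-trimethoxyphenoxy)benzene | COc1cc(OC)c(Oc2cc(OC)c(OC)c(OCc3ccccc3)c2)c(OC)c1 | intermediate
9 | AB phenol: 2,3-dimethoxy-5-(2,4,6-trimethoxyphenoxy)phenol | COc1cc(OC)c(Oc2cc(OC)c(OC)c(O)c2)c(OC)c1 | intermediate
10 | 2,3-dimethoxy-1,4-benzoquinone | COC1=C(OC)C(=O)C=CC1=O | starting material
11 | trans-5,6-dibromo-2,3-dimethoxycyclohex-2-ene-1,4-dione (racemic, one enantiomer drawn) | COC1=C(OC)C(=O)[C@@H](Br)[C@H](Br)C1=O | intermediate (not isolated)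
12 | 5-bromo-2,3-dimethoxy-1,4-benzoquinone | COC1=C(OC)C(=O)C(Br)=CC1=O | intermediate
13 | ABC quinone: 2,3-dimethoxy-5-[2,3-dimethoxy-5-(2,4,6-trimethoxyphenoxy)phenoxy]cyclohexa-2,5-diene-1,4-dione | COc1cc(OC)c(Oc2cc(OC)c(OC)c(OC3=CC(=O)C(OC)=C(OC)C3=O)c2)c(OC)c1 | intermediate
14 | ABC hydroquinone: 2,3-dimethoxy-5-[2,3-dimethoxy-5-(2,4,6-trimethoxyphenoxy)phenoxy]benzene-1,4-diol | COc1cc(OC)c(Oc2cc(OC)c(OC)c(Oc3cc(O)c(OC)c(OC)c3O)c2)c(OC)c1 | intermediate (not isolated)
15 | ABC mono-benzyl hydroquinone: 4-benzyloxy-2,3-dimethoxy-6-[2,3-dimethoxy-5-(2,4,6-trimethoxyphenoxy)phenoxy]phenol | COc1cc(OC)c(Oc2cc(OC)c(OC)c(Oc3cc(OCc4ccccc4)c(OC)c(OC)c3O)c2)c(OC)c1 | intermediate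
16 | ABCD aldehyde: 4-{4-benzyloxy-2,3-dimethoxy-6-[2,3-dimethoxy-5-(2,4,6-trimethoxyphenoxy)phenoxy]phenoxy}-2,6-dimethoxybenzaldehyde | COc1cc(OC)c(Oc2cc(OC)c(OC)c(Oc3cc(OCc4ccccc4)c(OC)c(OC)c3Oc3cc(OC)c(C=O)c(OC)c3)c2)c(OC)c1 | intermediate
17 | ABCD aryl formate: formate ester of 18 at the ring D C4 oxygen | COc1cc(OC)c(Oc2cc(OC)c(OC)c(Oc3cc(OCc4ccccc4)c(OC)c(OC)c3Oc3cc(OC)c(OC=O)c(OC)c3)c2)c(OC)c1 | intermediate (not isolated)
18 | ABCD phenol: 4-{4-benzyloxy-2,3-dimethoxy-6-[2,3-dimethoxy-5-(2,4,6-trimethoxyphenoxy)phenoxy]phenoxy}-2,6-dimethoxyphenol | COc1cc(OC)c(Oc2cc(OC)c(OC)c(Oc3cc(OCc4ccccc4)c(OC)c(OC)c3Oc3cc(OC)c(O)c(OC)c3)c2)c(OC)c1 | intermediate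
19 | ABCDE quinone: 18 whose ring D C4 oxygen carries a 4,5-dimethoxy-3,6-dioxocyclohexa-1,4-dien-1-yl group (ring E at the quinone level) | COc1cc(OC)c(Oc2cc(OC)c(OC)c(Oc3cc(OCc4ccccc4)c(OC)c(OC)c3Oc3cc(OC)c(OC4=CC(=O)C(OC)=C(OC)C4=O)c(OC)c3)c2)c(OC)c1 | intermediate
20 | ABCDE hydroquinone: 19 with the quinone ring reduced to the 1,4-diol | COc1cc(OC)c(Oc2cc(OC)c(OC)c(Oc3cc(OCc4ccccc4)c(OC)c(OC)c3Oc3cc(OC)c(Oc4cc(O)c(OC)c(OC)c4O)c(OC)c3)c2)c(OC)c1 | intermediate (not isolated)
21 | ABCDE mono-benzyl hydroquinone: 20 with the OH next to the ring E C–H benzylated (ring E: C1 O to ring D, C2 H, C3 OBn, C4 and C5 OMe, C6 OH) | COc1cc(OC)c(Oc2cc(OC)c(OC)c(Oc3cc(OCc4ccccc4)c(OC)c(OC)c3Oc3cc(OC)c(Oc4cc(OCc5ccccc5)c(OC)c(OC)c4O)c(OC)c3)c2)c(OC)c1 | intermediate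
22 | ABCDEF aldehyde: 21 whose ring E C6 oxygen carries a 4-formyl-3,5-dimethoxyphenyl group (ring F) | COc1cc(OC)c(Oc2cc(OC)c(OC)c(Oc3cc(OCc4ccccc4)c(OC)c(OC)c3Oc3cc(OC)c(Oc4cc(OCc5ccccc5)c(OC)c(OC)c4Oc4cc(OC)c(C=O)c(OC)c4)c(OC)c3)c2)c(OC)c1 | intermediate
23 | ABCDEF aryl formate: formate ester of 24 at the ring F C4 oxygen | COc1cc(OC)c(Oc2cc(OC)c(OC)c(Oc3cc(OCc4ccccc4)c(OC)c(OC)c3Oc3cc(OC)c(Oc4cc(OCc5ccccc5)c(OC)c(OC)c4Oc4cc(OC)c(OC=O)c(OC)c4)c(OC)c3)c2)c(OC)c1 | intermediate (not isolated)
24 | ABCDEF phenol: 22 with CHO replaced by OH (free OH on C4 of ring F between two OMe) | COc1cc(OC)c(Oc2cc(OC)c(OC)c(Oc3cc(OCc4ccccc4)c(OC)c(OC)c3Oc3cc(OC)c(Oc4cc(OCc5ccccc5)c(OC)c(OC)c4Oc4cc(OC)c(O)c(OC)c4)c(OC)c3)c2)c(OC)c1 | intermediate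
25 | ABCDEFG quinone: 24 whose ring F C4 oxygen carries a 4,5-dimethoxy-3,6-dioxocyclohexa-1,4-dien-1-yl group (ring G at the quinone level) | COc1cc(OC)c(Oc2cc(OC)c(OC)c(Oc3cc(OCc4ccccc4)c(OC)c(OC)c3Oc3cc(OC)c(Oc4cc(OCc5ccccc5)c(OC)c(OC)c4Oc4cc(OC)c(OC5=CC(=O)C(OC)=C(OC)C5=O)c(OC)c4)c(OC)c3)c2)c(OC)c1 | intermediate
26 | ABCDEFG hydroquinone: 25 with the quinone ring reduced to the 1,4-diol | COc1cc(OC)c(Oc2cc(OC)c(OC)c(Oc3cc(OCc4ccccc4)c(OC)c(OC)c3Oc3cc(OC)c(Oc4cc(OCc5ccccc5)c(OC)c(OC)c4Oc4cc(OC)c(Oc5cc(O)c(OC)c(OC)c5O)c(OC)c4)c(OC)c3)c2)c(OC)c1 | intermediate (not isolated)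
27 | ABCDEFG mono-benzyl hydroquinone: 26 with the OH next to the ring G C–H benzylated (ring G: C3 OBn, C4 and C5 OMe, C6 OH) | COc1cc(OC)c(Oc2cc(OC)c(OC)c(Oc3cc(OCc4ccccc4)c(OC)c(OC)c3Oc3cc(OC)c(Oc4cc(OCc5ccccc5)c(OC)c(OC)c4Oc4cc(OC)c(Oc5cc(OCc6ccccc6)c(OC)c(OC)c5O)c(OC)c4)c(OC)c3)c2)c(OC)c1 | intermediate
28 | octamer aldehyde: 27 whose ring G C6 oxygen carries a 4-formyl-3,5-dimethoxyphenyl group (ring H); 17 OMe, 3 OBn | COc1cc(OC)c(Oc2cc(OC)c(OC)c(Oc3cc(OCc4ccccc4)c(OC)c(OC)c3Oc3cc(OC)c(Oc4cc(OCc5ccccc5)c(OC)c(OC)c4Oc4cc(OC)c(Oc5cc(OCc6ccccc6)c(OC)c(OC)c5Oc5cc(OC)c(C=O)c(OC)c5)c(OC)c4)c(OC)c3)c2)c(OC)c1 | intermediate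
29 | octamer aryl formate: formate ester of 30 at the ring H C4 oxygen | COc1cc(OC)c(Oc2cc(OC)c(OC)c(Oc3cc(OCc4ccccc4)c(OC)c(OC)c3Oc3cc(OC)c(Oc4cc(OCc5ccccc5)c(OC)c(OC)c4Oc4cc(OC)c(Oc5cc(OCc6ccccc6)c(OC)c(OC)c5Oc5cc(OC)c(OC=O)c(OC)c5)c(OC)c4)c(OC)c3)c2)c(OC)c1 | intermediate (not isolated)
30 | octamer phenol: 28 with CHO replaced by OH (ring H 4-hydroxy-3,5-dimethoxyphenyl) | COc1cc(OC)c(Oc2cc(OC)c(OC)c(Oc3cc(OCc4ccccc4)c(OC)c(OC)c3Oc3cc(OC)c(Oc4cc(OCc5ccccc5)c(OC)c(OC)c4Oc4cc(OC)c(Oc5cc(OCc6ccccc6)c(OC)c(OC)c5Oc5cc(OC)c(O)c(OC)c5)c(OC)c4)c(OC)c3)c2)c(OC)c1 | intermediate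
31 | CNP0175816.0 (all 21 oxygens as free OH) | Oc1cc(O)c(Oc2cc(O)c(O)c(Oc3cc(O)c(O)c(O)c3Oc3cc(O)c(Oc4cc(O)c(O)c(O)c4Oc4cc(O)c(Oc5cc(O)c(O)c(O)c5Oc5cc(O)c(O)c(O)c5)c(O)c4)c(O)c3)c2)c(O)c1 | target

Total step count: 20 steps.
Longest linear sequence: 19 steps (steps 1 to 6 and 8 to 20, starting from 1; step 7 is a one-step side branch from 10).

Steps most likely to fail

1. Step 12 (the same concern applies to steps 8 and 16). The very electron-rich phenoxide may transfer an electron to the quinone instead of adding to it, which would consume the tetramer through phenoxyl radical chemistry. In step 8 the free ring carbons of 9 could also attack through carbon. The fallback replaces the quinone electrophile by an ortho-formyl aryl fluoride and reaches the quinone oxidation level only afterwards. It sets out from 18. Purchased 5-fluoro-1,2,3-trimethoxybenzene is formylated at its only free position type (Rieche formylation, Cl2CHOMe, TiCl4, CH2Cl2, 0 °C) to give 6-fluoro-2,3,4-trimethoxybenzaldehyde F1. SNAr of the phenoxide of 18 on F1 (Cs2CO3, DMSO, 110 °C, Ar) gives the pentamer ortho-aryloxy benzaldehyde F2. Dakin-type oxidation (mCPBA, then K2CO3, MeOH) passes through the pentamer aryl formate F3 to the pentamer phenol F4, whose new OH lies para to a methoxy group. Oxidative demethylation of this para-methoxyphenol with PhI(OAc)2 in MeCN/H2O at 0 °C gives the para-quinone, which is 19, where the route is rejoined.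

2. Step 9 (likewise steps 13 and 17). Site selectivity in the mono-benzylation may be poor, with alkylation at the hindered oxygen or at both oxygens, and the hydroquinone may be reoxidised by air under basic conditions. The fallback differentiates the two oxygens by ester cleavage rates and not by alkylation rates. It sets out from 13. Reductive acetylation (Zn, Ac2O, NaOAc, rt) gives the air-stable ABC hydroquinone diacetate F5. Methanolysis with catalytic K2CO3 in MeOH at −20 °C removes the less hindered acetate next to the ring C C–H and gives the ABC hydroquinone monoacetate F6. Mitsunobu benzylation under neutral conditions (BnOH, PPh3, DIAD, THF), which avoids acyl scrambling, gives the ABC benzyl ether acetate F7. Methanolysis of the hindered acetate (K2CO3, MeOH, rt, Ar) then gives 15.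

3. Step 20. Cleavage of twenty ethers may stop short of completion, and the free pyrogallol-type polyphenol may be degraded oxidatively during work-up and purification. The fallback isolates the product as a stable derivative and releases it afterwards. It sets out from 30. After the BBr3 and pentamethylbenzene treatment the crude polyphenol is acetylated without purification (Ac2O, pyridine, rt) to the henicosaacetate F8. F8 tolerates air and silica chromatography and can be separated from partly methylated material. Acid-catalysed transesterification (AcCl in degassed MeOH, which generates HCl, rt, Ar) followed by evaporation then gives 31.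

Further compounds
F1 | step 12 | 6-fluoro-2,3,4-trimethoxybenzaldehyde | O=Cc1c(F)cc(OC)c(OC)c1OC
F2 | step 12 | pentamer ortho-aryloxy benzaldehyde: 18 whose ring D C4 oxygen carries a 2-formyl-3,4,5-trimethoxyphenyl group | COc1cc(OC)c(Oc2cc(OC)c(OC)c(Oc3cc(OCc4ccccc4)c(OC)c(OC)c3Oc3cc(OC)c(Oc4cc(OC)c(OC)c(OC)c4C=O)c(OC)c3)c2)c(OC)c1
F3 | step 12 | pentamer aryl formate: F2 with CHO replaced by OCHO | COc1cc(OC)c(Oc2cc(OC)c(OC)c(Oc3cc(OCc4ccccc4)c(OC)c(OC)c3Oc3cc(OC)c(Oc4cc(OC)c(OC)c(OC)c4OC=O)c(OC)c3)c2)c(OC)c1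
F4 | step 12 | pentamer phenol: F2 with CHO replaced by OH | COc1cc(OC)c(Oc2cc(OC)c(OC)c(Oc3cc(OCc4ccccc4)c(OC)c(OC)c3Oc3cc(OC)c(Oc4cc(OC)c(OC)c(OC)c4O)c(OC)c3)c2)c(OC)c1
F5 | step 9 | ABC hydroquinone diacetate | COc1cc(OC)c(Oc2cc(OC)c(OC)c(Oc3cc(OC(C)=O)c(OC)c(OC)c3OC(C)=O)c2)c(OC)c1
F6 | step 9 | ABC hydroquinone monoacetate (hindered acetate kept, OH next to the ring C C–H free) | COc1cc(OC)c(Oc2cc(OC)c(OC)c(Oc3cc(O)c(OC)c(OC)c3OC(C)=O)c2)c(OC)c1
F7 | step 9 | ABC benzyl ether acetate | COc1cc(OC)c(Oc2cc(OC)c(OC)c(Oc3cc(OCc4ccccc4)c(OC)c(OC)c3OC(C)=O)c2)c(OC)c1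
F8 | step 20 | henicosaacetate of 31 | CC(=O)Oc1cc(OC(C)=O)c(Oc2cc(OC(C)=O)c(OC(C)=O)c(Oc3cc(OC(C)=O)c(OC(C)=O)c(OC(C)=O)c3Oc3cc(OC(C)=O)c(Oc4cc(OC(C)=O)c(OC(C)=O)c(OC(C)=O)c4Oc4cc(OC(C)=O)c(Oc5cc(OC(C)=O)c(OC(C)=O)c(OC(C)=O)c5Oc5cc(OC(C)=O)c(OC(C)=O)c(OC(C)=O)c5)c(OC(C)=O)c4)c(OC(C)=O)c3)c2)c(OC(C)=O)c1
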